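A charge of 0.22 mM of free catalyst faces 0.20 M of substrate in the elm flask, so each catalyst would have to turn over 909 times to finish. Elm stood at 30.1% after 120 h. It gained 0.8 percentage points in its last 24.0 h, against a scatter of 0.3 points. What must its end state be?

| setting | elm | ash | flask |
|---|---|---|---|
| substrate | 0.20 M | 0.13 M | 0.20 M |
| reagent | 0.24 M | 0.24 M | 0.240 M |
| free catalyst | 0.22 mM | 0.22 mM | 0.22 mM |
| impurity | 29 µM | 29 µM | 29 µM |
| temperature | 80 °C | 80 °C | 80 °C |
| remark | the very flask that is asked about, followed so far | run made earlier |  |
| time |  |  | 8.0 d |

| run | time / h | product / % |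
|---|---|---|
| elm | 8.00 | 7.8 |
| elm | 20.0 | 13.9 |
| elm | 40.0 | 20.6 |
| elm | 60.0 | 24.5 |
| elm | 96.0 | 29.3 |
| elm | 120 | 30.1 |
| ash | 4.00 | 5.0 |
| ash | 8.00 | 9.2 |
| ash | 12.0 | 12.5 |
| ash | 15.0 | 14.9 |
| ash | 20.0 | 17.9 |
| ash | 25.0 | 20.2 |

(scatter of a reading: 0.3 percentage points)

- Friday's: at 8.0 d add free catalyst, 50.0% of the amount charged, then wait 15 d
- Wednesday's: change nothing and wait 15 d more
- Saturday's: at 8.0 d take out 90% of the product then present, then wait 15 d
- Sunday's: at 8.0 d add reagent, 100% of the amount charged, then wait 15 d
- Monday's: at 8.0 d raise the temperature by 15 K, then wait 15 d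

- removed product is counted in
- the numbers in the tables scatter with a standard deviation of 0.3 percentage points
- additions bring no volume worth counting
- the earlier runs do not show what temperature does; that part of a forecast is a guess

1. product, in percent of the substrate first charged, at 8.0 d
2. the option that brings most further product ("none" if no option brings more than 2 percentage points) (Friday's / Wednesday's / Saturday's / Sunday's / Monday's / none)
3. product present, with what was taken out counted in, in percent of the substrate first charged, after Wednesday's
4. product present, with what was taken out counted in, in percent of the substrate first charged, after Saturday's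

Two chemists argue. The colleague sees a balance: the flask stops at a share of its substrate. In his view, taking out 90% of the product reopens that balance, so he bets on Saturday's.

The forecaster disagrees. My own reading of the tables goes against a fixed share too. At about the same share, ash gained 2.3 points in 5.00 h, but elm gained 3.9 points in 20.0 h. The colleague answers that ash holds more reagent per substrate, so its balance lies further on. The readings do not end the quarrel, but the options can.

The forecaster's view is that “catalyst is lost per turnover, roughly 280 turnovers each”. My own reckoning from elm's last reading gives 274 turnovers so far per catalyst charged. Call this the turnover budget, the product a catalyst charge yields before it stops; the field says turnover number. On this view the stop is an amount of product, not a share. By my reckoning, Friday's addition buys about 15 points.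

The forecast gives 31% now, 31.3% after Wednesday's, 31.8% after Saturday's, and names Friday's as best.

The flask gives 33.0% at 8.0 d. Friday's brings 20 points, the most of the options. Saturday's brings 1.7 points, level with Wednesday's, and both end at 34.7%.

    free catalyst + impurity → spent catalyst A (k = 1.20 × 10⁵ M⁻¹ h⁻¹, Ea = 50.0 kJ mol⁻¹)
    catalyst intermediate A ⇌ released group + catalyst intermediate B (K = 0.160 M, k = 300 h⁻¹, Ea = 97.0 kJ mol⁻¹, ΔH = −30.0 kJ mol⁻¹)
    catalyst intermediate C → free catalyst + product (k = 38.0 h⁻¹, Ea = 95.0 kJ mol⁻¹)
    substrate + catalyst intermediate B ⇌ catalyst intermediate C (K = 4.30 M⁻¹, k = 510 M⁻¹ h⁻¹, Ea = 72.0 kJ mol⁻¹, ΔH = −5.00 kJ mol⁻¹)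
    substrate + catalyst intermediate B → spent catalyst B (k = 0.340 M⁻¹ h⁻¹, Ea = 72.0 kJ mol⁻¹)
    reagent + free catalyst ⇌ catalyst intermediate A (K = 1.50 M⁻¹, k = 1200 M⁻¹ h⁻¹, Ea = 46.0 kJ mol⁻¹, ΔH = −81.0 kJ mol⁻¹)
    (constants at 80 °C)

Part of the reason for the stop is the reaction of substrate with catalyst intermediate B to spent catalyst B, acting together with the falling back of catalyst intermediate C. The run without that reaction reaches 64.2% at 8.0 d, not 33.0%. The colleague's stopping share describes this flask as charged: 34.8% after 1920 h, which is 316 turnovers. The neighbour charged with 0.50 M of substrate stands at another share, 13.8% at 8.0 d, yet at 314 turnovers, where elm's budget gave 12.0%.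

The readings come from a simulation on assumed constants, noise included.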